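**Retrosynthetic overview**
1. Last operations: the C6 prenyl group (phenoxide C-alkylation) and the free 7-OH (chelation-controlled demethylation) are added to a 5,7-dimethoxycoumarin aryl cyclohexenyl ketone.
2. Cyclohexene C1=C2: intramolecular aldol condensation of a 1,7-keto aldehyde; the aldehyde comes from ozonolysis of the citronellal isopropylidene group, the carbinol from Felkin-controlled methyl addition to an aldehyde.
3. Key bond C1–C6 (inside the 1,4-dioxygenated unit ArC(=O)–C1–C6–CH(OH)CH3): an α-acyl radical from an 8-bromoacetylcoumarin, electrophilic at the ketone α-carbon, is joined to the enamine α-carbon of (R)-citronellal under photoredox/imidazolidinone catalysis. C5 comes from citronellal, C6 from the catalyst.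
4. Bromoketone: Friedel–Crafts bromoacetylation at C8 of 5,7-dimethoxy-3,4-dimethylcoumarin, which comes from a Pechmann condensation.
5. Ring order: benzene ring bought, pyranone ring first (Pechmann), cyclohexene ring last (aldol condensation).

Assumption: (R)-citronellal of high enantiomeric purity is taken as commercial; coumarin locants (O1 to C8a) are used for the core, and the cyclohexene locants of the target (C1 carbonyl-bearing, C5 methyl, C6 hydroxyethyl) are used for the same carbons in open-chain precursors.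

**Route**

Step 1
Reactants: 1 3,5-dimethoxyphenol; 2 ethyl 2-methyl-3-oxobutanoate
Product: 3 5,7-dimethoxy-3,4-dimethyl-2H-chromen-2-one
Conditions: conc. H2SO4, 0 °C to rt, 12 h; ice water
Reagents that add atoms: none
Why: Pechmann condensation (transesterification, ring closure ortho to the phenol oxygen, dehydration) of an electron-rich phenol whose two ortho positions are equivalent, so only one coumarin can form and no stereocentre is created.

Step 2
Reactants: 3 5,7-dimethoxy-3,4-dimethyl-2H-chromen-2-one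
Product: 4 8-(2-bromoacetyl)-5,7-dimethoxy-3,4-dimethyl-2H-chromen-2-one
Conditions: BrCH2COBr (1.3 equiv), AlCl3 (2.5 equiv), CH2Cl2, −10 to 0 °C, 2 h; ice/1 M HCl
Reagents that add atoms: bromoacetyl bromide, BrCC(Br)=O
Why: Friedel–Crafts acylation goes to C8, which is para to the 5-methoxy and ortho to the 7-methoxy group and less hindered than C6 between two methoxy groups, while the low temperature keeps AlCl3 from cleaving the ortho methyl ether.

Step 3
Reactants: 4 8-(2-bromoacetyl)-5,7-dimethoxy-3,4-dimethyl-2H-chromen-2-one; 5 (R)-citronellal, (3R)-3,7-dimethyloct-6-enal (2 equiv)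
Product: 6 (2S,3R)-2-[2-(5,7-dimethoxy-3,4-dimethyl-2-oxo-2H-chromen-8-yl)-2-oxoethyl]-3,7-dimethyloct-6-enal
Conditions: Ru(bpy)3Cl2 (0.5 mol %), (2R,5S)-2-tert-butyl-3,5-dimethylimidazolidin-4-one·TfOH (20 mol %), 2,6-lutidine (2 equiv), DMF, blue LED or household fluorescent lamp, 23 °C; crude product used at once
Reagents that add atoms: none
Why: Photoredox organocatalytic α-alkylation of an aldehyde (MacMillan type), in which single-electron reduction of 4 by the reduced ruthenium photocatalyst gives an electrophilic α-acyl radical (an enolonium-type synthon) that adds to the Si face of the (E)-enamine of 5 left open by the imidazolidinone, so that two natively nucleophilic α-carbons are joined as a 1,4-dicarbonyl and the new centre (later ring C6) is set 2S under catalyst control next to the 3R centre from citronellal.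

Step 4
Reactants: 6 (2S,3R)-2-[2-(5,7-dimethoxy-3,4-dimethyl-2-oxo-2H-chromen-8-yl)-2-oxoethyl]-3,7-dimethyloct-6-enal
Product: 7 8-[(3S,4R)-3-[(1S)-1-hydroxyethyl]-4,8-dimethylnon-7-enoyl]-5,7-dimethoxy-3,4-dimethyl-2H-chromen-2-one
Conditions: MeTi(OiPr)3 (1.5 equiv), THF, −78 to −30 °C; aq. NH4Cl
Reagents that add atoms: methyltitanium triisopropoxide, C[Ti](OC(C)C)(OC(C)C)OC(C)C
Why: Chemoselective 1,2-addition of a non-basic methyltitanium reagent to the aldehyde (the di-ortho-substituted aryl ketone and the lactone do not react and the α-centre is not epimerised) under Felkin–Anh control with the branched C4 alkyl group as the large substituent, which gives the (1S)-carbinol with an expected dr of about 5:1, the minor epimer being removed by chromatography.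

Step 5
Reactants: 7 8-[(3S,4R)-3-[(1S)-1-hydroxyethyl]-4,8-dimethylnon-7-enoyl]-5,7-dimethoxy-3,4-dimethyl-2H-chromen-2-one
Product: 9 (4R,5S)-7-(5,7-dimethoxy-3,4-dimethyl-2-oxo-2H-chromen-8-yl)-5-[(1S)-1-hydroxyethyl]-4-methyl-7-oxoheptanal, via secondary ozonide 8 (not isolated)
Conditions: O3, CH2Cl2, −78 °C, Sudan Red 7B as end-point indicator; then Me2S (5 equiv), −78 °C to rt
Reagents that add atoms: ozone, [O-][O+]=O
Why: Ozonolysis with reductive work-up, in which the isolated trisubstituted alkene reacts far faster than the tetrasubstituted conjugated coumarin double bond or the acylated arene, so the isopropylidene group is cut to the C2 aldehyde without touching any stereocentre.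

Step 6
Reactants: 9 (4R,5S)-7-(5,7-dimethoxy-3,4-dimethyl-2-oxo-2H-chromen-8-yl)-5-[(1S)-1-hydroxyethyl]-4-methyl-7-oxoheptanal
Product: 11 8-{[(5R,6R)-6-[(1S)-1-hydroxyethyl]-5-methylcyclohex-1-en-1-yl]carbonyl}-5,7-dimethoxy-3,4-dimethyl-2H-chromen-2-one, via aldol adduct 10 (not isolated)
Conditions: KOH (0.3 equiv), MeOH, 0.01 M, 0 °C to rt; then 1 M HCl to pH 3
Reagents that add atoms: none
Why: Intramolecular aldol condensation (6-enolexo-exo-trig) in which the ketone enolate at C1 attacks the unhindered aldehyde, the reverse pairing being blocked by the shielded di-ortho-substituted aryl ketone, and E1cB loss of water gives the conjugated C1=C2 enone while the non-acidic C5, C6 and carbinol centres stay untouched.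

Step 7
Reactants: 11 8-{[(5R,6R)-6-[(1S)-1-hydroxyethyl]-5-methylcyclohex-1-en-1-yl]carbonyl}-5,7-dimethoxy-3,4-dimethyl-2H-chromen-2-one
Product: 12 7-hydroxy-8-{[(5R,6R)-6-[(1S)-1-hydroxyethyl]-5-methylcyclohex-1-en-1-yl]carbonyl}-5-methoxy-3,4-dimethyl-2H-chromen-2-one
Conditions: BCl3 (3 equiv, 1 M in CH2Cl2), CH2Cl2, −78 to 0 °C; aq. NaHCO3
Reagents that add atoms: none
Why: Chelation-controlled aryl methyl ether cleavage, in which BCl3 bound to the ketone oxygen removes only the methyl of the ortho 7-methoxy group while the 5-methoxy group para to the ketone is not activated, with no change at the stereocentres.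

Step 8
Reactants: 12 7-hydroxy-8-{[(5R,6R)-6-[(1S)-1-hydroxyethyl]-5-methylcyclohex-1-en-1-yl]carbonyl}-5-methoxy-3,4-dimethyl-2H-chromen-2-one
Product: 13 7-hydroxy-8-{[(5R,6R)-6-[(1S)-1-hydroxyethyl]-5-methylcyclohex-1-en-1-yl]carbonyl}-5-methoxy-3,4-dimethyl-6-(3-methylbut-2-en-1-yl)-2H-chromen-2-one (CNP0197455.1)
Conditions: prenyl bromide (1.5 equiv), 10% aq. KOH, 0 °C, 3 h; then cold 1 M HCl
Reagents that add atoms: prenyl bromide (1-bromo-3-methylbut-2-ene), CC(C)=CCBr
Why: ortho-C-Alkylation of a phenoxide in water, where solvation of the oxygen favours attack through carbon and C6 is the only free ring position, so the prenyl group is installed without protecting the side-chain alcohol and all three stereocentres are unchanged.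

**Compound list**
1 | 3,5-dimethoxyphenol | COc1cc(O)cc(OC)c1 | starting material
2 | ethyl 2-methyl-3-oxobutanoate (ethyl 2-methylacetoacetate) | CCOC(=O)C(C)C(C)=O | starting material
3 | 5,7-dimethoxy-3,4-dimethyl-2H-chromen-2-one | COc1cc(OC)c2c(C)c(C)c(=O)oc2c1 | intermediate
4 | 8-(2-bromoacetyl)-5,7-dimethoxy-3,4-dimethyl-2H-chromen-2-one | COc1cc(OC)c2c(C)c(C)c(=O)oc2c1C(=O)CBr | intermediate
5 | (R)-citronellal, (3R)-3,7-dimethyloct-6-enal | CC(C)=CCC[C@@H](C)CC=O | starting material
6 | (2S,3R)-2-[2-(5,7-dimethoxy-3,4-dimethyl-2-oxo-2H-chromen-8-yl)-2-oxoethyl]-3,7-dimethyloct-6-enal | CC(C)=CCC[C@@H](C)[C@H](CC(=O)c1c(OC)cc(OC)c2c(C)c(C)c(=O)oc12)C=O | intermediate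
7 | 8-[(3S,4R)-3-[(1S)-1-hydroxyethyl]-4,8-dimethylnon-7-enoyl]-5,7-dimethoxy-3,4-dimethyl-2H-chromen-2-one | CC(C)=CCC[C@@H](C)[C@H](CC(=O)c1c(OC)cc(OC)c2c(C)c(C)c(=O)oc12)[C@H](C)O | intermediate
8 | secondary ozonide, 8-{(3S,4R)-6-(5,5-dimethyl-1,2,4-trioxolan-3-yl)-3-[(1S)-1-hydroxyethyl]-4-methylhexanoyl}-5,7-dimethoxy-3,4-dimethyl-2H-chromen-2-one (epimers at the trioxolane carbon, not isolated) | CC1(C)OOC(CC[C@@H](C)[C@H](CC(=O)c2c(OC)cc(OC)c3c(C)c(C)c(=O)oc23)[C@H](C)O)O1 | intermediate
9 | (4R,5S)-7-(5,7-dimethoxy-3,4-dimethyl-2-oxo-2H-chromen-8-yl)-5-[(1S)-1-hydroxyethyl]-4-methyl-7-oxoheptanal | O=CCC[C@@H](C)[C@H](CC(=O)c1c(OC)cc(OC)c2c(C)c(C)c(=O)oc12)[C@H](C)O | intermediate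
10 | aldol adduct, 8-{[(5R,6R)-2-hydroxy-6-[(1S)-1-hydroxyethyl]-5-methylcyclohexyl]carbonyl}-5,7-dimethoxy-3,4-dimethyl-2H-chromen-2-one (epimers at ring C1 and C2, not isolated) | COc1cc(OC)c2c(C)c(C)c(=O)oc2c1C(=O)C1C(O)CC[C@@H](C)[C@H]1[C@H](C)O | intermediate
11 | 8-{[(5R,6R)-6-[(1S)-1-hydroxyethyl]-5-methylcyclohex-1-en-1-yl]carbonyl}-5,7-dimethoxy-3,4-dimethyl-2H-chromen-2-one | COc1cc(OC)c2c(C)c(C)c(=O)oc2c1C(=O)C1=CCC[C@@H](C)[C@H]1[C@H](C)O | intermediate
12 | 7-hydroxy-8-{[(5R,6R)-6-[(1S)-1-hydroxyethyl]-5-methylcyclohex-1-en-1-yl]carbonyl}-5-methoxy-3,4-dimethyl-2H-chromen-2-one | COc1cc(O)c(C(=O)C2=CCC[C@@H](C)[C@H]2[C@H](C)O)c2oc(=O)c(C)c(C)c12 | intermediate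
13 | 7-hydroxy-8-{[(5R,6R)-6-[(1S)-1-hydroxyethyl]-5-methylcyclohex-1-en-1-yl]carbonyl}-5-methoxy-3,4-dimethyl-6-(3-methylbut-2-en-1-yl)-2H-chromen-2-one | COc1c(CC=C(C)C)c(O)c(C(=O)C2=CCC[C@@H](C)[C@H]2[C@H](C)O)c2oc(=O)c(C)c(C)c12 | target

**Step count and risks**
Total steps: 8. Longest linear sequence: 8 steps (1 to 13); 5 enters at step 3.

The three steps most likely to fail:

Step 3. The hindered, electron-rich bromoketone may be reduced slowly or give poor diastereocontrol next to the resident centre. The fallback sets out from 5, uses 4 as before and comes back at 6. Condense 5 with (R)-1-amino-2-(methoxymethyl)pyrrolidine (CH2Cl2, MgSO4, rt) to give the RAMP hydrazone of citronellal F1. Deprotonate it with LiN(iPr)2 (THF, 0 °C) and alkylate the azaenolate with 4 at −100 °C, which gives the alkylated hydrazone F2 under auxiliary control (the RAMP enantiomer delivers the electrophile to the face needed for 2S). Cleave F2 with saturated aqueous oxalic acid/Et2O at rt to release 6.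

Step 6. The base-mediated closure may suffer from aldehyde self-condensation, enolisation on the wrong side or lactone opening. The fallback sets out from 7 (so it also bypasses step 5) and comes back at 11. Direct α-methylenation of the ketone (paraformaldehyde, iPr2NH·TFA, THF, reflux) gives the α-methylene ketone F3. Ring-closing metathesis with second-generation Grubbs catalyst (5 mol %, toluene, 80 °C) between its 1,1-disubstituted enone alkene and the trisubstituted alkene, with loss of isobutene, gives 11.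

Step 8. O-alkylation, low conversion or phenoxide/enone side reactions may spoil the direct C-prenylation. The fallback sets out from 12 and comes back at 13. Iodinate the only free ring position with N-iodosuccinimide (MeCN, 0 °C) to give the 6-iodide F4. Couple F4 under neutral Stille conditions with tributyl(3-methylbut-2-en-1-yl)stannane and Pd(PPh3)4 (DMF, 80 °C) to give 13.

Further compounds
F1 | step 3 | RAMP hydrazone of citronellal, (E)-N-[(3R)-3,7-dimethyloct-6-en-1-ylidene]-(2R)-2-(methoxymethyl)pyrrolidin-1-amine | CC(C)=CCC[C@@H](C)C/C=N/N1CCC[C@@H]1COC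
F2 | step 3 | alkylated hydrazone, RAMP hydrazone of 6 with (2S,3R) configuration in the aldehyde-derived chain | CC(C)=CCC[C@@H](C)[C@H](CC(=O)c1c(OC)cc(OC)c2c(C)c(C)c(=O)oc12)/C=N/N1CCC[C@@H]1COC
F3 | step 6 | α-methylene ketone, 8-{(3R,4R)-3-[(1S)-1-hydroxyethyl]-4,8-dimethyl-2-methylidenenon-7-enoyl}-5,7-dimethoxy-3,4-dimethyl-2H-chromen-2-one | CC(C)=CCC[C@@H](C)[C@H](C(=C)C(=O)c1c(OC)cc(OC)c2c(C)c(C)c(=O)oc12)[C@H](C)O
F4 | step 8 | 6-iodide, 7-hydroxy-8-{[(5R,6R)-6-[(1S)-1-hydroxyethyl]-5-methylcyclohex-1-en-1-yl]carbonyl}-6-iodo-5-methoxy-3,4-dimethyl-2H-chromen-2-one | COc1c(I)c(O)c(C(=O)C2=CCC[C@@H](C)[C@H]2[C@H](C)O)c2oc(=O)c(C)c(C)c12
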